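## Retrosynthetic overview

1. Numbering: C4 = CMe2, C5=C6 = alkene, C8 = CH–CH3, C9 = quaternary C, C10 = ring-fusion CH, C11 = ArCH2; ring A = C1–C5/C10, ring B = C5–C10; arene C1′ (on C11), C2′ (O-sulfate), C3′ (CHO), C4′/C5′ (OH).
2. Feature used: ring A carries only CH2 groups at C1–C3 and its C9–C10 bond can be an aryl–alkyl bond, so a 4-methoxyphenyl ring (ipso carbon = C10, OMe on C3) serves as ring A in aromatic form and is dearomatised late.
3. Key disconnection C5–C6: Friedel–Crafts acylation closes ring B onto the anisole; the acid precursor comes from a C8–C9 Michael disconnection (arylacetate enolate + chiral N-crotonoyl imide, sets C8).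
4. After ring B: C9–CH3 by enolate methylation anti to C8–CH3, Birch reduction of ring A, C4 gem-dimethylation, C3 deoxygenation, then reduction of the C6 enone hydrazone (allylic diazene) puts H on C10 and the alkene at C5=C6.
5. C11–C1′ by aryllithium addition and radical deoxygenation; C3′ formylation, C2′ sulfation, deallylation last. Ring order: ring A (as purchased arene) → ring B (step 4) → attachment of the preformed benzenoid ring (step 21).

Key step: step 4

Remark 1: the target is drawn as the free aryl hydrogen sulfate; the sulfate is carried as its sodium salt (40, 41) and protonated only in the last work-up.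
Remark 2: three centres are left uncontrolled on purpose because both epimers converge: C9 in 5–9 (drawn as one epimer, planarised in step 5), the C6 carbinol carbon in 11–19 and the C11 carbinol carbon in 33–35 (drawn without descriptor).
Remark 3: enolates, alkoxides and phenoxides of numbered compounds are not numbered separately.

## Route

Step 1
Reactants: 1 (S)-4-benzyl-2-oxazolidinone; 2 (E)-crotonoyl chloride
Product: 3 (S)-4-benzyl-3-[(E)-but-2-enoyl]oxazolidin-2-one
Conditions: n-BuLi, THF, −78 °C; then 2, −78 → 0 °C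
Reagents that add atoms: none
Why: N-acylation of the lithiated oxazolidinone by the acid chloride (standard imide formation), which leaves the E alkene and the auxiliary stereocentre untouched.

Step 2
Reactants: 4 methyl 2-(4-methoxyphenyl)acetate; 3 (S)-4-benzyl-3-[(E)-but-2-enoyl]oxazolidin-2-one
Product: 5 (S)-4-benzyl-3-[(3R,4S)-5-methoxy-4-(4-methoxyphenyl)-3-methyl-5-oxopentanoyl]oxazolidin-2-one
Conditions: LiN(i-Pr)2, THF, −78 °C; then 3, −78 °C; AcOH
Reagents that add atoms: none
Why: Michael addition of the ester lithium enolate to the lithium-chelated syn-s-cis N-enoyl imide; the benzyl group of the (S)-auxiliary shields one β-face, so C8–C9 bond formation on the other face should give (R)-C8, while C9 is not controlled and need not be.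

Step 3
Reactants: 5 (S)-4-benzyl-3-[(3R,4S)-5-methoxy-4-(4-methoxyphenyl)-3-methyl-5-oxopentanoyl]oxazolidin-2-one
Product: 7 (3R,4S)-5-methoxy-4-(4-methoxyphenyl)-3-methyl-5-oxopentanoic acid, via peroxy acid 6 (not isolated)
Conditions: LiOH, H2O2, THF/H2O, 0 °C; then Na2SO3; then 1 M HCl
Reagents that add atoms: hydrogen peroxide (used as LiOOH), OO
Why: hydroperoxide attacks the exocyclic imide carbonyl selectively (LiOOH cleavage of N-acyloxazolidinones) and faster than it saponifies the hindered α-aryl methyl ester; sulfite reduces the peracid and C8 has no acidic hydrogen.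

Step 4
Reactants: 7 (3R,4S)-5-methoxy-4-(4-methoxyphenyl)-3-methyl-5-oxopentanoic acid
Product: 9 methyl (1S,2R)-6-methoxy-2-methyl-4-oxo-1,2,3,4-tetrahydronaphthalene-1-carboxylate, via acid chloride 8 (not isolated)
Conditions: (COCl)2, DMF (cat.), CH2Cl2, 0 °C → rt; concentrate; SnCl4, CH2Cl2, −20 → 0 °C
Reagents that add atoms: none
Why: Oxalyl chloride turns the C6 acid into its chloride and SnCl4 ionises it to an acylium ion that attacks the anisole carbon C5 ortho to the C9-bearing ipso carbon, after which the σ-complex loses a proton (intramolecular Friedel–Crafts acylation, the closure of 4-arylbutanoyl chlorides to 1-tetralones known for the 7-methoxy-1-tetralone series). Ring B is closed as a six-membered ring by 6-exo attack of the arene on the acylium carbon, which forms the C5–C6 bond. No stereocentre is made; C8 is remote from any acidic site and keeps its R configuration, and epimerisation at C9 would be harmless. The step needs only regio- and chemoselectivity: the two ortho positions are equivalent, the tether forces attack meta to OMe (an ipso attack would reach the same tetralone by acyl shift), and the C11 ester cannot compete because it could close only a four-membered ring. SnCl4 at or below 0 °C is preferred to AlCl3 so that the aryl methyl ether and the methyl ester survive.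

Step 5
Reactants: 9 methyl (1S,2R)-6-methoxy-2-methyl-4-oxo-1,2,3,4-tetrahydronaphthalene-1-carboxylate
Product: 10 methyl (1R,2R)-6-methoxy-1,2-dimethyl-4-oxo-1,2,3,4-tetrahydronaphthalene-1-carboxylate
Conditions: KN(SiMe3)2 (1.05 equiv), THF, −78 °C; MeI, −78 → −40 °C
Reagents that add atoms: iodomethane, CI
Why: enolate alkylation at C9, whose hydrogen (benzylic, α to the ester, conjugated through the ring with the C6 ketone) is far more acidic than C7–H2; allylic 1,3-strain with the exocyclic enolate puts the C8 methyl pseudoaxial and MeI enters on the opposite face, so the new C9 methyl is trans to the C8 methyl.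

Step 6
Reactants: 10 methyl (1R,2R)-6-methoxy-1,2-dimethyl-4-oxo-1,2,3,4-tetrahydronaphthalene-1-carboxylate
Product: 11 (3R,4R)-4-(hydroxymethyl)-7-methoxy-3,4-dimethyl-1,2,3,4-tetrahydronaphthalen-1-ol (C6 epimers)
Conditions: LiAlH4, THF, 0 °C → reflux; H2O/NaOH work-up
Reagents that add atoms: none
Why: hydride reduction of the neopentyl ester to the C11 alcohol and of the ketone to the C6 carbinol in one operation; the C6 configuration is irrelevant because that carbon is re-oxidised in step 13.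

Step 7
Reactants: 11 (3R,4R)-4-(hydroxymethyl)-7-methoxy-3,4-dimethyl-1,2,3,4-tetrahydronaphthalen-1-ol
Product: 12 (3R,4R)-4-(hydroxymethyl)-7-methoxy-3,4-dimethyl-1,2,3,4,5,8-hexahydronaphthalen-1-ol
Conditions: n-BuLi (2.1 equiv), THF, −78 °C; then Li, NH3(l), t-BuOH, −78 → −33 °C; isoprene, then NH4Cl
Reagents that add atoms: none
Why: Birch reduction with the regiochemistry of 6-methoxytetralin (protonation at C1 and C4, leaving the C2=C3 enol ether and the tetrasubstituted C5=C10 alkene); the C6 oxygen is held as its lithium alkoxide, which is not expelled from the radical anion, and excess metal is destroyed before the ammonium salt is added so that benzylic hydrogenolysis is suppressed.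

Step 8
Reactants: 12 (3R,4R)-4-(hydroxymethyl)-7-methoxy-3,4-dimethyl-1,2,3,4,5,8-hexahydronaphthalen-1-ol
Product: 13 (5R,6R)-8-hydroxy-5-(hydroxymethyl)-5,6-dimethyl-3,4,5,6,7,8-hexahydronaphthalen-2(1H)-one
Conditions: oxalic acid, MeOH/H2O, 0 °C → rt
Reagents that add atoms: water, O
Why: mild acid hydrolysis of the enol ether (protonation at C2) frees the C3 ketone without moving the C5=C10 alkene into conjugation, as is usual for Birch products.

Step 9
Reactants: 13 (5R,6R)-8-hydroxy-5-(hydroxymethyl)-5,6-dimethyl-3,4,5,6,7,8-hexahydronaphthalen-2(1H)-one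
Product: 14 (5R,6R)-8-(tert-butyldimethylsilyloxy)-5-[(tert-butyldimethylsilyloxy)methyl]-5,6-dimethyl-3,4,5,6,7,8-hexahydronaphthalen-2(1H)-one
Conditions: t-BuMe2SiCl, imidazole, DMF, 40 °C
Reagents that add atoms: tert-butyldimethylsilyl chloride, CC(C)(C)[Si](C)(C)Cl
Why: silylation of both hydroxyls so that neither is O-methylated in step 10; the groups are stable to alkoxide base and removable with fluoride.

Step 10
Reactants: 14 (5R,6R)-8-(tert-butyldimethylsilyloxy)-5-[(tert-butyldimethylsilyloxy)methyl]-5,6-dimethyl-3,4,5,6,7,8-hexahydronaphthalen-2(1H)-one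
Product: 16 (5R,6R)-8-(tert-butyldimethylsilyloxy)-5-[(tert-butyldimethylsilyloxy)methyl]-1,1,5,6-tetramethyl-3,4,5,6,7,8-hexahydronaphthalen-2(1H)-one, via monomethyl ketone 15 (not isolated)
Conditions: t-BuOK (2.5 equiv), t-BuOH/THF, 0 °C; MeI, 0 °C → rt
Reagents that add atoms: iodomethane, CI
Why: C4 lies between the C3 carbonyl and the C5=C10 alkene, so the base forms the extended dienolate (O–C3=C4–C5=C10) and MeI reacts twice at its α-carbon C4 (the classical dialkylation to 4,4-dimethyl-3-ketones); once C4 is quaternary the alkene is locked at C5=C10.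

Step 11
Reactants: 16 (5R,6R)-8-(tert-butyldimethylsilyloxy)-5-[(tert-butyldimethylsilyloxy)methyl]-1,1,5,6-tetramethyl-3,4,5,6,7,8-hexahydronaphthalen-2(1H)-one
Product: 17 (5R,6R)-8-hydroxy-5-(hydroxymethyl)-1,1,5,6-tetramethyl-3,4,5,6,7,8-hexahydronaphthalen-2(1H)-one
Conditions: Bu4NF, THF, rt → 50 °C
Reagents that add atoms: none
Why: fluoride cleaves both silyl ethers, so that the following strongly basic reduction is run on a substrate of defined composition.

Step 12
Reactants: 17 (5R,6R)-8-hydroxy-5-(hydroxymethyl)-1,1,5,6-tetramethyl-3,4,5,6,7,8-hexahydronaphthalen-2(1H)-one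
Product: 19 (3R,4R)-4-(hydroxymethyl)-3,4,8,8-tetramethyl-1,2,3,4,5,6,7,8-octahydronaphthalen-1-ol, via hydrazone 18 (not isolated)
Conditions: N2H4·H2O, KOH, diethylene glycol, 130 °C then 200 °C
Reagents that add atoms: none
Why: Wolff–Kishner reduction (Huang-Minlon procedure) removes the C3 carbonyl as it does in 4,4-dimethyl-3-keto terpenoids; the alkene is not conjugated with the ketone and free alcohols tolerate the conditions.

Step 13
Reactants: 19 (3R,4R)-4-(hydroxymethyl)-3,4,8,8-tetramethyl-1,2,3,4,5,6,7,8-octahydronaphthalen-1-ol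
Product: 20 (3R,4R)-4-(hydroxymethyl)-3,4,8,8-tetramethyl-3,4,5,6,7,8-hexahydronaphthalen-1(2H)-one
Conditions: MnO2, CH2Cl2, rt
Reagents that add atoms: none
Why: MnO2 oxidises only the allylic C6 carbinol and leaves the saturated neopentyl C11 alcohol; both C6 epimers converge on the C6 enone.

Step 14
Reactants: 20 (3R,4R)-4-(hydroxymethyl)-3,4,8,8-tetramethyl-3,4,5,6,7,8-hexahydronaphthalen-1(2H)-one
Product: 21 N′-[(3R,4R)-4-(hydroxymethyl)-3,4,8,8-tetramethyl-3,4,5,6,7,8-hexahydronaphthalen-1(2H)-ylidene]-4-methylbenzenesulfonohydrazide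
Conditions: TsNHNH2, EtOH, AcOH (cat.), 70 °C
Reagents that add atoms: p-toluenesulfonyl hydrazide, Cc1ccc(cc1)S(=O)(=O)NN
Why: acid-catalysed condensation of the enone carbonyl with the sulfonyl hydrazide; the C7 methylene side of C6 is open enough for hydrazone formation despite the peri C4 methyl groups.

Step 15
Reactants: 21 N′-[(3R,4R)-4-(hydroxymethyl)-3,4,8,8-tetramethyl-3,4,5,6,7,8-hexahydronaphthalen-1(2H)-ylidene]-4-methylbenzenesulfonohydrazide
Product: 24 [(1R,2R,8aR)-1,2,5,5-tetramethyl-1,2,3,5,6,7,8,8a-octahydronaphthalen-1-yl]methanol, via allylic tosylhydrazine 22 (not isolated), via allylic diazene 23 (not isolated)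
Conditions: catecholborane, CHCl3, 0 °C → rt; then NaOAc·3H2O, reflux
Reagents that add atoms: none
Why: catecholborane reduction of an α,β-unsaturated tosylhydrazone with alkene transposition: hydride adds to C6, acetate eliminates sulfinate, and the allylic diazene loses N2 in a suprafacial retro-ene 1,5-hydrogen shift that puts H on C10 and the alkene at C5=C6; hydride should attack C6 anti to the C8 methyl (as in 1,2-reductions of 5-substituted cyclohexenones), so the diazene and then the C10 hydrogen end up cis to the C8 methyl and to C11, the configuration of the target.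

Step 16
Reactants: 24 [(1R,2R,8aR)-1,2,5,5-tetramethyl-1,2,3,5,6,7,8,8a-octahydronaphthalen-1-yl]methanol
Product: 25 (1R,2R,8aR)-1,2,5,5-tetramethyl-1,2,3,5,6,7,8,8a-octahydronaphthalene-1-carbaldehyde
Conditions: Dess–Martin periodinane, CH2Cl2, rt
Reagents that add atoms: none
Why: periodinane oxidation of the primary alcohol; the aldehyde has no α-hydrogen and cannot epimerise, and the alkene is inert.

Step 17
Reactants: 26 3,4-dihydroxybenzaldehyde
Product: 27 3,4-bis(allyloxy)benzaldehyde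
Conditions: allyl bromide, K2CO3, DMF, 60 °C
Reagents that add atoms: allyl bromide, C=CCBr
Why: Williamson etherification of both phenols; allyl ethers are chosen because they can be removed at the end without hydrogenation or acid.

Step 18
Reactants: 27 3,4-bis(allyloxy)benzaldehyde
Product: 29 3,4-bis(allyloxy)phenol, via aryl formate 28 (not isolated)
Conditions: mCPBA (1.1 equiv), CH2Cl2, 0 °C → rt; then K2CO3 (cat.), MeOH, rt
Reagents that add atoms: 3-chloroperoxybenzoic acid, OOC(=O)c1cccc(Cl)c1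
Why: Baeyer–Villiger (Dakin-type) oxidation in which the electron-rich aryl group migrates, followed by formate methanolysis; aryl migration is faster than epoxidation of the electron-poor monosubstituted allyl alkenes.

Step 19
Reactants: 29 3,4-bis(allyloxy)phenol
Product: 30 4,5-bis(allyloxy)-2-bromophenol
Conditions: NBS, MeCN, −20 → 0 °C
Reagents that add atoms: N-bromosuccinimide, O=C1CCC(=O)N1Br
Why: electrophilic bromination at the position ortho to OH and para to an allyloxy group, the most activated and least hindered site; ring bromination of the phenol is much faster than reaction at the allyl groups.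

Step 20
Reactants: 30 4,5-bis(allyloxy)-2-bromophenol
Product: 31 1,2-bis(allyloxy)-4-bromo-5-(methoxymethoxy)benzene
Conditions: MeOCH2Cl, i-Pr2NEt, CH2Cl2, 0 °C → rt
Reagents that add atoms: chloromethyl methyl ether, COCCl
Why: O-alkylation of the phenol to the MOM acetal, which stabilises the ortho aryllithium and can be removed later with the allyl ethers in place.

Step 21
Reactants: 31 1,2-bis(allyloxy)-4-bromo-5-(methoxymethoxy)benzene; 25 (1R,2R,8aR)-1,2,5,5-tetramethyl-1,2,3,5,6,7,8,8a-octahydronaphthalene-1-carbaldehyde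
Product: 33 [4,5-bis(allyloxy)-2-(methoxymethoxy)phenyl][(1R,2R,8aR)-1,2,5,5-tetramethyl-1,2,3,5,6,7,8,8a-octahydronaphthalen-1-yl]methanol (C11 epimers), via aryllithium 32 (not isolated)
Conditions: n-BuLi, THF, −78 °C; then 25, −78 → −20 °C; H2O
Reagents that add atoms: none
Why: bromine–lithium exchange and 1,2-addition of the aryllithium to the non-enolisable neopentyl aldehyde, the usual way to join an arene to a decalin aldehyde of this kind; the new carbinol centre is removed in step 23.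

Step 22
Reactants: 33 [4,5-bis(allyloxy)-2-(methoxymethoxy)phenyl][(1R,2R,8aR)-1,2,5,5-tetramethyl-1,2,3,5,6,7,8,8a-octahydronaphthalen-1-yl]methanol
Product: 35 O-{[4,5-bis(allyloxy)-2-(methoxymethoxy)phenyl][(1R,2R,8aR)-1,2,5,5-tetramethyl-1,2,3,5,6,7,8,8a-octahydronaphthalen-1-yl]methyl} S-methyl dithiocarbonate, via sodium xanthate 34 (not isolated)
Conditions: NaN(SiMe3)2, THF, −78 → 0 °C; CS2; then MeI
Reagents that add atoms: carbon disulfide, S=C=S; iodomethane, CI
Why: xanthate formation from the hindered alkoxide; C9 is quaternary, so no β-hydrogen is available for thermal elimination.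

Step 23
Reactants: 35 O-{[4,5-bis(allyloxy)-2-(methoxymethoxy)phenyl][(1R,2R,8aR)-1,2,5,5-tetramethyl-1,2,3,5,6,7,8,8a-octahydronaphthalen-1-yl]methyl} S-methyl dithiocarbonate
Product: 36 1,2-bis(allyloxy)-4-(methoxymethoxy)-5-{[(1R,2R,8aS)-1,2,5,5-tetramethyl-1,2,3,5,6,7,8,8a-octahydronaphthalen-1-yl]methyl}benzene
Conditions: Bu3SnH, AIBN (cat.), toluene, 110 °C
Reagents that add atoms: none
Why: Barton–McCombie deoxygenation through the benzylic C11 radical, which can only close a four-membered ring (on C5) or a five-membered ring in the endo mode (on C6) and is therefore simply reduced; stannyl radical addition to the thiocarbonyl is much faster than to the allyl ethers.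

Step 24
Reactants: 36 1,2-bis(allyloxy)-4-(methoxymethoxy)-5-{[(1R,2R,8aS)-1,2,5,5-tetramethyl-1,2,3,5,6,7,8,8a-octahydronaphthalen-1-yl]methyl}benzene
Product: 37 4,5-bis(allyloxy)-2-{[(1R,2R,8aS)-1,2,5,5-tetramethyl-1,2,3,5,6,7,8,8a-octahydronaphthalen-1-yl]methyl}phenol
Conditions: HCl (cat.), MeOH/THF, 40 °C
Reagents that add atoms: none
Why: acid-catalysed acetal exchange removes the aryl MOM group; dilute acid is too weak to protonate the trisubstituted C5=C6 alkene, and allyl aryl ethers are stable to it.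

Step 25
Reactants: 37 4,5-bis(allyloxy)-2-{[(1R,2R,8aS)-1,2,5,5-tetramethyl-1,2,3,5,6,7,8,8a-octahydronaphthalen-1-yl]methyl}phenol
Product: 39 5,6-bis(allyloxy)-2-hydroxy-3-{[(1R,2R,8aS)-1,2,5,5-tetramethyl-1,2,3,5,6,7,8,8a-octahydronaphthalen-1-yl]methyl}benzaldehyde, via salicyl alcohol 38 (not isolated)
Conditions: MgCl2, Et3N, (CH2O)n, MeCN, reflux; then 1 M HCl
Reagents that add atoms: paraformaldehyde (formaldehyde), C=O
Why: magnesium phenoxide-directed ortho-formylation (hydroxymethylation inside the magnesium chelate, then hydride transfer to a second formaldehyde); it can only reach C3′, the single free position ortho to the phenol oxygen, and uses no strong base or acid.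

Step 26
Reactants: 39 5,6-bis(allyloxy)-2-hydroxy-3-{[(1R,2R,8aS)-1,2,5,5-tetramethyl-1,2,3,5,6,7,8,8a-octahydronaphthalen-1-yl]methyl}benzaldehyde
Product: 40 sodium 3,4-bis(allyloxy)-2-formyl-6-{[(1R,2R,8aS)-1,2,5,5-tetramethyl-1,2,3,5,6,7,8,8a-octahydronaphthalen-1-yl]methyl}phenyl sulfate
Conditions: SO3·pyridine, pyridine, 50 °C; then aq. NaHCO3
Reagents that add atoms: sulfur trioxide–pyridine complex, O=S(=O)([O-])[n+]1ccccc1; sodium hydrogen carbonate, [Na+].OC([O-])=O
Why: O-sulfation of the only free phenol by the amine–SO3 complex; warming compensates for the hydrogen bond to the ortho aldehyde, and the reagent does not attack the alkenes or the aldehyde.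

Step 27
Reactants: 40 sodium 3,4-bis(allyloxy)-2-formyl-6-{[(1R,2R,8aS)-1,2,5,5-tetramethyl-1,2,3,5,6,7,8,8a-octahydronaphthalen-1-yl]methyl}phenyl sulfate
Product: 42 2-formyl-3,4-dihydroxy-6-{[(1R,2R,8aS)-1,2,5,5-tetramethyl-1,2,3,5,6,7,8,8a-octahydronaphthalen-1-yl]methyl}phenyl hydrogen sulfate (target), via sodium salt 41 (not isolated)
Conditions: Pd(PPh3)4 (5 mol%), morpholine, THF, rt (degassed); then 1 M HCl to pH 2, 0 °C, EtOAc/n-BuOH extraction
Reagents that add atoms: none
Why: Tsuji–Trost deallylation (π-allylpalladium formation from the aryl allyl ethers, capture of allyl by morpholine) frees the catechol under neutral, non-reducing conditions that spare the C5=C6 alkene, the aldehyde and the sulfate; brief cold acidification then gives the hydrogen sulfate as drawn.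

## Compound list

1 | (S)-4-benzyl-2-oxazolidinone | O=C1N[C@@H](Cc2ccccc2)CO1 | starting material
2 | (E)-crotonoyl chloride | C/C=C/C(=O)Cl | starting material
3 | (S)-4-benzyl-3-[(E)-but-2-enoyl]oxazolidin-2-one | C/C=C/C(=O)N1[C@@H](Cc2ccccc2)COC1=O | intermediate
4 | methyl 2-(4-methoxyphenyl)acetate | COC(=O)Cc1ccc(OC)cc1 | starting material
5 | (S)-4-benzyl-3-[(3R,4S)-5-methoxy-4-(4-methoxyphenyl)-3-methyl-5-oxopentanoyl]oxazolidin-2-one | C[C@H](CC(=O)N1[C@@H](Cc2ccccc2)COC1=O)[C@H](C(=O)OC)c1ccc(OC)cc1 | intermediate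
6 | (3R,4S)-5-methoxy-4-(4-methoxyphenyl)-3-methyl-5-oxopentaneperoxoic acid | C[C@H](CC(=O)OO)[C@H](C(=O)OC)c1ccc(OC)cc1 | intermediate (not isolated)
7 | (3R,4S)-5-methoxy-4-(4-methoxyphenyl)-3-methyl-5-oxopentanoic acid | C[C@H](CC(=O)O)[C@H](C(=O)OC)c1ccc(OC)cc1 | intermediate (key-step precursor)
8 | methyl (2S,3R)-5-chloro-2-(4-methoxyphenyl)-3-methyl-5-oxopentanoate | C[C@H](CC(=O)Cl)[C@H](C(=O)OC)c1ccc(OC)cc1 | intermediate (not isolated)
9 | methyl (1S,2R)-6-methoxy-2-methyl-4-oxo-1,2,3,4-tetrahydronaphthalene-1-carboxylate (a 7-methoxy-1-tetralone in ketone-based numbering) | C[C@@H]1CC(=O)c2cc(OC)ccc2[C@H]1C(=O)OC | intermediate (key-step product)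
10 | methyl (1R,2R)-6-methoxy-1,2-dimethyl-4-oxo-1,2,3,4-tetrahydronaphthalene-1-carboxylate | C[C@@H]1CC(=O)c2cc(OC)ccc2[C@]1(C)C(=O)OC | intermediate
11 | (3R,4R)-4-(hydroxymethyl)-7-methoxy-3,4-dimethyl-1,2,3,4-tetrahydronaphthalen-1-ol (C6 epimers) | C[C@@H]1CC(O)c2cc(OC)ccc2[C@]1(C)CO | intermediate
12 | (3R,4R)-4-(hydroxymethyl)-7-methoxy-3,4-dimethyl-1,2,3,4,5,8-hexahydronaphthalen-1-ol | C[C@@H]1CC(O)C2=C(CC=C(OC)C2)[C@]1(C)CO | intermediate
13 | (5R,6R)-8-hydroxy-5-(hydroxymethyl)-5,6-dimethyl-3,4,5,6,7,8-hexahydronaphthalen-2(1H)-one | C[C@@H]1CC(O)C2=C(CCC(=O)C2)[C@]1(C)CO | intermediate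
14 | (5R,6R)-8-(tert-butyldimethylsilyloxy)-5-[(tert-butyldimethylsilyloxy)methyl]-5,6-dimethyl-3,4,5,6,7,8-hexahydronaphthalen-2(1H)-one | C[C@@H]1CC(O[Si](C)(C)C(C)(C)C)C2=C(CCC(=O)C2)[C@]1(C)CO[Si](C)(C)C(C)(C)C | intermediate
15 | (5R,6R)-8-(tert-butyldimethylsilyloxy)-5-[(tert-butyldimethylsilyloxy)methyl]-1,5,6-trimethyl-3,4,5,6,7,8-hexahydronaphthalen-2(1H)-one | C[C@@H]1CC(O[Si](C)(C)C(C)(C)C)C2=C(CCC(=O)C2C)[C@]1(C)CO[Si](C)(C)C(C)(C)C | intermediate (not isolated)
16 | (5R,6R)-8-(tert-butyldimethylsilyloxy)-5-[(tert-butyldimethylsilyloxy)methyl]-1,1,5,6-tetramethyl-3,4,5,6,7,8-hexahydronaphthalen-2(1H)-one | C[C@@H]1CC(O[Si](C)(C)C(C)(C)C)C2=C(CCC(=O)C2(C)C)[C@]1(C)CO[Si](C)(C)C(C)(C)C | intermediate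
17 | (5R,6R)-8-hydroxy-5-(hydroxymethyl)-1,1,5,6-tetramethyl-3,4,5,6,7,8-hexahydronaphthalen-2(1H)-one | C[C@@H]1CC(O)C2=C(CCC(=O)C2(C)C)[C@]1(C)CO | intermediate
18 | hydrazone of 17 at C3 | C[C@@H]1CC(O)C2=C(CCC(=NN)C2(C)C)[C@]1(C)CO | intermediate (not isolated)
19 | (3R,4R)-4-(hydroxymethyl)-3,4,8,8-tetramethyl-1,2,3,4,5,6,7,8-octahydronaphthalen-1-ol (C6 epimers) | C[C@@H]1CC(O)C2=C(CCCC2(C)C)[C@]1(C)CO | intermediate
20 | (3R,4R)-4-(hydroxymethyl)-3,4,8,8-tetramethyl-3,4,5,6,7,8-hexahydronaphthalen-1(2H)-one | C[C@@H]1CC(=O)C2=C(CCCC2(C)C)[C@]1(C)CO | intermediate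
21 | N′-[(3R,4R)-4-(hydroxymethyl)-3,4,8,8-tetramethyl-3,4,5,6,7,8-hexahydronaphthalen-1(2H)-ylidene]-4-methylbenzenesulfonohydrazide | C[C@@H]1CC(=NNS(=O)(=O)c3ccc(C)cc3)C2=C(CCCC2(C)C)[C@]1(C)CO | intermediate
22 | N′-[(1S,3R,4R)-4-(hydroxymethyl)-3,4,8,8-tetramethyl-1,2,3,4,5,6,7,8-octahydronaphthalen-1-yl]-4-methylbenzenesulfonohydrazide (C6–N cis to the C8 methyl; formed as its boron adduct) | C[C@@H]1C[C@H](NNS(=O)(=O)c3ccc(C)cc3)C2=C(CCCC2(C)C)[C@]1(C)CO | intermediate (not isolated)
23 | [(1R,2R,4S)-4-diazenyl-1,2,5,5-tetramethyl-1,2,3,4,5,6,7,8-octahydronaphthalen-1-yl]methanol | C[C@@H]1C[C@H](N=N)C2=C(CCCC2(C)C)[C@]1(C)CO | intermediate (not isolated)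
24 | [(1R,2R,8aR)-1,2,5,5-tetramethyl-1,2,3,5,6,7,8,8a-octahydronaphthalen-1-yl]methanol | C[C@@H]1CC=C2[C@@H](CCCC2(C)C)[C@]1(C)CO | intermediate
25 | (1R,2R,8aR)-1,2,5,5-tetramethyl-1,2,3,5,6,7,8,8a-octahydronaphthalene-1-carbaldehyde | C[C@@H]1CC=C2[C@@H](CCCC2(C)C)[C@]1(C)C=O | intermediate
26 | 3,4-dihydroxybenzaldehyde | O=Cc1ccc(O)c(O)c1 | starting material
27 | 3,4-bis(allyloxy)benzaldehyde | O=Cc1ccc(OCC=C)c(OCC=C)c1 | intermediate
28 | 3,4-bis(allyloxy)phenyl formate | O=COc1ccc(OCC=C)c(OCC=C)c1 | intermediate (not isolated)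
29 | 3,4-bis(allyloxy)phenol | Oc1ccc(OCC=C)c(OCC=C)c1 | intermediate
30 | 4,5-bis(allyloxy)-2-bromophenol | Oc1cc(OCC=C)c(OCC=C)cc1Br | intermediate
31 | 1,2-bis(allyloxy)-4-bromo-5-(methoxymethoxy)benzene | COCOc1cc(OCC=C)c(OCC=C)cc1Br | intermediate
32 | [4,5-bis(allyloxy)-2-(methoxymethoxy)phenyl]lithium | COCOc1cc(OCC=C)c(OCC=C)cc1[Li] | intermediate (not isolated)
33 | [4,5-bis(allyloxy)-2-(methoxymethoxy)phenyl][(1R,2R,8aR)-1,2,5,5-tetramethyl-1,2,3,5,6,7,8,8a-octahydronaphthalen-1-yl]methanol (C11 epimers) | C[C@@H]1CC=C2[C@@H](CCCC2(C)C)[C@]1(C)C(O)c1cc(OCC=C)c(OCC=C)cc1OCOC | intermediate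
34 | sodium O-alkyl dithiocarbonate (xanthate salt) of 33 | C[C@@H]1CC=C2[C@@H](CCCC2(C)C)[C@]1(C)C(OC(=S)[S-])c1cc(OCC=C)c(OCC=C)cc1OCOC.[Na+] | intermediate (not isolated)
35 | O-{[4,5-bis(allyloxy)-2-(methoxymethoxy)phenyl][(1R,2R,8aR)-1,2,5,5-tetramethyl-1,2,3,5,6,7,8,8a-octahydronaphthalen-1-yl]methyl} S-methyl dithiocarbonate | C[C@@H]1CC=C2[C@@H](CCCC2(C)C)[C@]1(C)C(OC(=S)SC)c1cc(OCC=C)c(OCC=C)cc1OCOC | intermediate
36 | 1,2-bis(allyloxy)-4-(methoxymethoxy)-5-{[(1R,2R,8aS)-1,2,5,5-tetramethyl-1,2,3,5,6,7,8,8a-octahydronaphthalen-1-yl]methyl}benzene | C[C@@H]1CC=C2[C@@H](CCCC2(C)C)[C@]1(C)Cc1cc(OCC=C)c(OCC=C)cc1OCOC | intermediate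
37 | 4,5-bis(allyloxy)-2-{[(1R,2R,8aS)-1,2,5,5-tetramethyl-1,2,3,5,6,7,8,8a-octahydronaphthalen-1-yl]methyl}phenol | C[C@@H]1CC=C2[C@@H](CCCC2(C)C)[C@]1(C)Cc1cc(OCC=C)c(OCC=C)cc1O | intermediate
38 | 3,4-bis(allyloxy)-2-(hydroxymethyl)-6-{[(1R,2R,8aS)-1,2,5,5-tetramethyl-1,2,3,5,6,7,8,8a-octahydronaphthalen-1-yl]methyl}phenol | C[C@@H]1CC=C2[C@@H](CCCC2(C)C)[C@]1(C)Cc1cc(OCC=C)c(OCC=C)c(CO)c1O | intermediate (not isolated)
39 | 5,6-bis(allyloxy)-2-hydroxy-3-{[(1R,2R,8aS)-1,2,5,5-tetramethyl-1,2,3,5,6,7,8,8a-octahydronaphthalen-1-yl]methyl}benzaldehyde | C[C@@H]1CC=C2[C@@H](CCCC2(C)C)[C@]1(C)Cc1cc(OCC=C)c(OCC=C)c(C=O)c1O | intermediate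
40 | sodium 3,4-bis(allyloxy)-2-formyl-6-{[(1R,2R,8aS)-1,2,5,5-tetramethyl-1,2,3,5,6,7,8,8a-octahydronaphthalen-1-yl]methyl}phenyl sulfate | C[C@@H]1CC=C2[C@@H](CCCC2(C)C)[C@]1(C)Cc1cc(OCC=C)c(OCC=C)c(C=O)c1OS(=O)(=O)[O-].[Na+] | intermediate
41 | sodium 2-formyl-3,4-dihydroxy-6-{[(1R,2R,8aS)-1,2,5,5-tetramethyl-1,2,3,5,6,7,8,8a-octahydronaphthalen-1-yl]methyl}phenyl sulfate | C[C@@H]1CC=C2[C@@H](CCCC2(C)C)[C@]1(C)Cc1cc(O)c(O)c(C=O)c1OS(=O)(=O)[O-].[Na+] | intermediate (not isolated)
42 | 2-formyl-3,4-dihydroxy-6-{[(1R,2R,8aS)-1,2,5,5-tetramethyl-1,2,3,5,6,7,8,8a-octahydronaphthalen-1-yl]methyl}phenyl hydrogen sulfate | C[C@@H]1CC=C2[C@@H](CCCC2(C)C)[C@]1(C)Cc1cc(O)c(O)c(C=O)c1OS(=O)(=O)O | target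

## Step count

Total steps: 27. Longest linear sequence: 23 steps (steps 1–16 and 21–27); the arene branch is steps 17–20.

## Steps most likely to fail

Step 15 (with the hydrazone of step 14). What may go wrong: the peri C4 methyl groups slow hydrazone formation, and hydride may reach C6 of the hydrazone from both faces, so that the diazene forms on both faces and C10 is scrambled. Fallback (sets out from 20, returns at 24): the diazene is made by an invertive Mitsunobu displacement on a C6 carbinol of defined configuration instead of by hydrazone reduction. NaBH4/CeCl3·7H2O (MeOH, −78 °C) should reduce 20 mainly to (1S,3R,4R)-4-(hydroxymethyl)-3,4,8,8-tetramethyl-1,2,3,4,5,6,7,8-octahydronaphthalen-1-ol F1, with the C6 hydroxyl cis to the C8 methyl. The C6 epimers are separable. F1 would be inverted with 4-nitrobenzoic acid, PPh3 and DIAD to (1R,3R,4R)-4-(hydroxymethyl)-3,4,8,8-tetramethyl-1,2,3,4,5,6,7,8-octahydronaphthalen-1-yl 4-nitrobenzoate F2 and methanolysed (K2CO3, MeOH) to (1R,3R,4R)-4-(hydroxymethyl)-3,4,8,8-tetramethyl-1,2,3,4,5,6,7,8-octahydronaphthalen-1-ol F3; any of this epimer formed directly in the reduction is used as it is. Treatment of F3 with 2-nitrobenzenesulfonylhydrazide, PPh3 and DEAD (THF, −30 °C → rt) should displace the C6 oxygen with inversion to give N-[(1S,3R,4R)-4-(hydroxymethyl)-3,4,8,8-tetramethyl-1,2,3,4,5,6,7,8-octahydronaphthalen-1-yl]-2-nitrobenzenesulfonohydrazide F4. On warming this loses the sulfinic acid to give the same diazene 23 and then N2 to give 24. The neopentyl C11 hydroxyl cannot be displaced under these conditions.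

Step 7. What may go wrong: benzylic C–O hydrogenolysis of the C6 alkoxide in the anisole radical anion, so that the C6 oxygen is lost during the ring reduction. Fallback (sets out from 11, returns at 16): the oxygen is allowed to go and is put back at C6 after dearomatisation by the γ-oxidation known for 4-en-3-ones. Li/NH3/EtOH with an NH4Cl quench would take 11 to [(1R,2R)-6-methoxy-1,2-dimethyl-1,2,3,4,5,8-hexahydronaphthalen-1-yl]methanol F5. Aqueous HCl in MeOH would give the conjugated enone (5R,6R)-5-(hydroxymethyl)-5,6-dimethyl-4,4a,5,6,7,8-hexahydronaphthalen-2(3H)-one F6. Isopropenyl acetate/TsOH would give the dienol acetate [(1R,2R)-6-acetoxy-1,2-dimethyl-1,2,3,7,8,8a-hexahydronaphthalen-1-yl]methyl acetate F7, whose C5=C6 bond is attacked by buffered mCPBA to give [(1R,2R)-4-hydroxy-1,2-dimethyl-6-oxo-1,2,3,4,6,7,8,8a-octahydronaphthalen-1-yl]methyl acetate F8. K2CO3/MeOH would give (5R,6R)-8-hydroxy-5-(hydroxymethyl)-5,6-dimethyl-4,4a,5,6,7,8-hexahydronaphthalen-2(3H)-one F9, and t-BuMe2SiCl/imidazole its bis-silyl ether (5R,6R)-8-(tert-butyldimethylsilyloxy)-5-[(tert-butyldimethylsilyloxy)methyl]-5,6-dimethyl-4,4a,5,6,7,8-hexahydronaphthalen-2(3H)-one F10. Under the conditions of step 10 (t-BuOK, MeI) F10 should be deprotonated at C10, since C6 carries the silyloxy group, to the same dienolate as 14 and be methylated twice at C4 to give 16. The C10 configuration of F6–F10 does not matter because that carbon becomes sp2 again. The weak point of this fallback is the site of that γ-deprotonation.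

Step 2. What may go wrong: attack of the enolate on the imide carbonyl instead of the β-carbon, and weak facial discrimination if the imide is not held in the lithium chelate, which would lower the enantiomeric purity of everything that follows. Fallback (replaces steps 1–3; it sets out not from a route compound but from purchased material and returns at 7): C8 is taken from the chiral pool and the C9–aryl bond is made by enolate arylation. The starting material is methyl hydrogen (R)-3-methylglutarate, (R)-5-methoxy-3-methyl-5-oxopentanoic acid F11. LiN(SiMe3)2 (2.2 equiv, THF, −78 °C) deprotonates the acid and then only the ester α-carbon C9. Transmetalation with ZnCl2 and coupling with 4-bromoanisole under Pd(dba)2/P(t-Bu)3 catalysis should give 7 as a C9 epimer mixture, which serves step 4 as well as a single epimer.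

Further compounds
F1 | step 15 | (1S,3R,4R)-4-(hydroxymethyl)-3,4,8,8-tetramethyl-1,2,3,4,5,6,7,8-octahydronaphthalen-1-ol | C[C@@H]1C[C@H](O)C2=C(CCCC2(C)C)[C@]1(C)CO
F2 | step 15 | (1R,3R,4R)-4-(hydroxymethyl)-3,4,8,8-tetramethyl-1,2,3,4,5,6,7,8-octahydronaphthalen-1-yl 4-nitrobenzoate | C[C@@H]1C[C@@H](OC(=O)c3ccc(cc3)[N+](=O)[O-])C2=C(CCCC2(C)C)[C@]1(C)CO
F3 | step 15 | (1R,3R,4R)-4-(hydroxymethyl)-3,4,8,8-tetramethyl-1,2,3,4,5,6,7,8-octahydronaphthalen-1-ol | C[C@@H]1C[C@@H](O)C2=C(CCCC2(C)C)[C@]1(C)CO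
F4 | step 15 | N-[(1S,3R,4R)-4-(hydroxymethyl)-3,4,8,8-tetramethyl-1,2,3,4,5,6,7,8-octahydronaphthalen-1-yl]-2-nitrobenzenesulfonohydrazide | C[C@@H]1C[C@H](N(N)S(=O)(=O)c3ccccc3[N+](=O)[O-])C2=C(CCCC2(C)C)[C@]1(C)CO
F5 | step 7 | [(1R,2R)-6-methoxy-1,2-dimethyl-1,2,3,4,5,8-hexahydronaphthalen-1-yl]methanol | C[C@@H]1CCC2=C(CC=C(OC)C2)[C@]1(C)CO
F6 | step 7 | (5R,6R)-5-(hydroxymethyl)-5,6-dimethyl-4,4a,5,6,7,8-hexahydronaphthalen-2(3H)-one | C[C@@H]1CCC2=CC(=O)CCC2[C@]1(C)CO
F7 | step 7 | [(1R,2R)-6-acetoxy-1,2-dimethyl-1,2,3,7,8,8a-hexahydronaphthalen-1-yl]methyl acetate | C[C@@H]1CC=C2C=C(OC(C)=O)CCC2[C@]1(C)COC(C)=O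
F8 | step 7 | [(1R,2R)-4-hydroxy-1,2-dimethyl-6-oxo-1,2,3,4,6,7,8,8a-octahydronaphthalen-1-yl]methyl acetate | C[C@@H]1CC(O)C2=CC(=O)CCC2[C@]1(C)COC(C)=O
F9 | step 7 | (5R,6R)-8-hydroxy-5-(hydroxymethyl)-5,6-dimethyl-4,4a,5,6,7,8-hexahydronaphthalen-2(3H)-one | C[C@@H]1CC(O)C2=CC(=O)CCC2[C@]1(C)CO
F10 | step 7 | (5R,6R)-8-(tert-butyldimethylsilyloxy)-5-[(tert-butyldimethylsilyloxy)methyl]-5,6-dimethyl-4,4a,5,6,7,8-hexahydronaphthalen-2(3H)-one | C[C@@H]1CC(O[Si](C)(C)C(C)(C)C)C2=CC(=O)CCC2[C@]1(C)CO[Si](C)(C)C(C)(C)C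
F11 | step 2 | (R)-5-methoxy-3-methyl-5-oxopentanoic acid | C[C@H](CC(=O)O)CC(=O)OC
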